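**Plan**

Locants: oxepane/cyclohexane half numbered as a chain C2–C11 (C2 = O–CMe2, C3 = CHOH, C6 = C–Me, C7 = CH–O, C10 = C(OH)Me, C11 = CH), linker C12–C13, hydroazulene by azulene locants with a prime.
Cuts, in retrosynthetic order: three O–Si bonds; C10–CH3; O–C2 together with C6–C11 (one cascade); C11=C12 (enone by cross-metathesis); in the hydroazulene C5'–allyl, C1'–C8a', C8'=C8a', C5'–C6', C3a'–C4'.
Enabling feature: the ether oxygen bridges C7 and the gem-dimethyl carbon C2, C3 bears OH, and quaternary C6(Me) is bonded to C11 next to the C10 carbinol. This is the imprint of a (3R,6R,7R)-bis-epoxide of an E-geranyl chain whose two tertiary epoxide carbons (C6, C2) are opened in turn by the carbon of a C10 enol silane and by the C7 oxygen.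
Forward: cycloheptenone by ring-closing metathesis, cyclopentanol by ketyl–enone cyclization, allyl handle by Stork–Danheiser addition; the bis-epoxy vinyl ketone is joined by cross-metathesis; one silyl triflate cascade closes the cyclohexanone and, last of all rings, the oxepane; methyl addition and desilylation finish.
Stereochemistry: C3a' from Ir-catalysed asymmetric allylic alkylation; C1' and C8a' relayed from C3a' in the SmI2 cyclization; C7' from Corey–Bakshi–Shibata reduction; C3, C6, C7 from Shi epoxidation (C6 inverted in the cascade); C11 from the chair transition state; C10 from equatorial methyl attack.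

Key step: step 18

Assumption: the Shi ketone derived from D-fructose gives the R-configured epoxides on both trisubstituted alkenes of 20, and the phosphoramidite enantiomer used in step 2 is the one that gives the 3R centre.

**Route**

Step 1
Reactants: 1 hex-5-en-2-one; 2 allyl methyl carbonate
Product: 3 methyl (2E)-6-oxohept-2-en-1-yl carbonate
Conditions: second-generation Grubbs catalyst (2 mol %), 2 (4 equiv), CH2Cl2, 40 °C
Reagents that add atoms: none
Why: Olefin cross-metathesis of a terminal alkene with an excess of an allylic carbonate should give the E-configured linear allylic carbonate required for the iridium allylation.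

Step 2
Reactants: 3 methyl (2E)-6-oxohept-2-en-1-yl carbonate; 4 1-methoxy-2-methyl-1-(trimethylsilyloxy)prop-1-ene
Product: 5 methyl (3R)-3-ethenyl-2,2-dimethyl-6-oxoheptanoate
Conditions: [Ir(cod)Cl]2 (2 mol %), binaphthol-derived N,N-bis(1-phenylethyl)phosphoramidite (4 mol %), THF, 23 °C
Reagents that add atoms: none
Why: Iridium-catalysed asymmetric allylic alkylation with a silyl ketene acetal as ester enolate equivalent should give the branched product, the chiral iridium allyl complex directing attack to one allyl face and so setting the 3R centre (C3a') beside the new quaternary carbon.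

Step 3
Reactants: 5 methyl (3R)-3-ethenyl-2,2-dimethyl-6-oxoheptanoate
Product: 6 (3R)-3-ethenyl-2,2-dimethylheptane-1,6-diol (both C6 epimers)
Conditions: LiAlH4, Et2O, 0 °C
Reagents that add atoms: none
Why: Hydride reduction of ester and ketone together avoids a protecting group, the two carbinol epimers converging again in step 4.

Step 4
Reactants: 6 (3R)-3-ethenyl-2,2-dimethylheptane-1,6-diol
Product: 7 (3R)-3-ethenyl-2,2-dimethyl-6-oxoheptanal
Conditions: Dess–Martin periodinane (2.5 equiv), NaHCO3, CH2Cl2, 23 °C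
Reagents that add atoms: none
Why: Dess–Martin oxidation should convert the neopentyl primary alcohol to the non-enolisable aldehyde and the secondary alcohol to the methyl ketone without touching the vinyl group.

Step 5
Reactants: 7 (3R)-3-ethenyl-2,2-dimethyl-6-oxoheptanal; 8 (4E)-hex-4-en-3-one
Product: 9 (2E,8R)-8-ethenyl-6-hydroxy-5,7,7-trimethyldodec-2-ene-4,11-dione (5,6-syn isomers)
Conditions: 8, Bu2BOTf, i-Pr2NEt, CH2Cl2, −78 °C; then 7, −78 to 0 °C; pH 7 buffer, MeOH, H2O2, 0 °C
Reagents that add atoms: none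
Why: A boron-mediated aldol addition of the (Z)-enolate of the ethyl ketone should add to the aldehyde and leave the methyl ketone alone; the C5 and C6 centres it creates become trigonal later, so their mixture is of no consequence.

Step 6
Reactants: 9 (2E,8R)-8-ethenyl-6-hydroxy-5,7,7-trimethyldodec-2-ene-4,11-dione
Product: 10 (4R)-6-hydroxy-5,5,7-trimethyl-4-(3-oxobutyl)cyclohept-2-en-1-one
Conditions: second-generation Grubbs catalyst (5 mol %), CH2Cl2 (5 mM), 40 °C
Reagents that add atoms: none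
Why: Ring-closing metathesis between the propenyl ketone and the vinyl group should close the cycloheptenone, the seven-membered ring of the hydroazulene.

Step 7
Reactants: 10 (4R)-6-hydroxy-5,5,7-trimethyl-4-(3-oxobutyl)cyclohept-2-en-1-one
Product: 11 (1R,3aR,8aR)-1,5-dihydroxy-1,4,4,6-tetramethyldecahydroazulen-7-one (C5/C6 isomers)
Conditions: SmI2 (2.5 equiv), HMPA, t-BuOH (2 equiv), THF, −78 °C
Reagents that add atoms: none
Why: In this SmI2 (divalent samarium) ketyl–enone reductive cyclization the ketyl adds 5-exo to the enone β-carbon from the face of its tether on C3a', which enforces the cis ring fusion at C8a', and the bulky samarium alkoxide turns away from the enolate carbon C8', which places the C1' hydroxyl cis to H-8a'.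

Step 8
Reactants: 11 (1R,3aR,8aR)-1,5-dihydroxy-1,4,4,6-tetramethyldecahydroazulen-7-one
Product: 12 (1R,3aR,8aR)-1-hydroxy-1,4,4,6-tetramethyloctahydroazulene-5,7-dione
Conditions: Dess–Martin periodinane, NaHCO3, CH2Cl2, 23 °C
Reagents that add atoms: none
Why: Dess–Martin oxidation of the secondary alcohol should give the 2-methyl-1,3-dione, the tertiary alcohol being inert and the C5'/C6' isomers converging.

Step 9
Reactants: 12 (1R,3aR,8aR)-1-hydroxy-1,4,4,6-tetramethyloctahydroazulene-5,7-dione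
Product: 13 (1R,3aR,8aR)-1-hydroxy-7-methoxy-1,4,4,6-tetramethyl-2,3,3a,4,8,8a-hexahydroazulen-5(1H)-one
Conditions: HC(OMe)3, p-TsOH·H2O (cat.), MeOH, 23 °C
Reagents that add atoms: trimethyl orthoformate, COC(OC)OC
Why: Acid-catalysed enol ether formation on an unsymmetrical 1,3-dione should take place at the carbonyl remote from the gem-dimethyl group (C7'), which leaves the hindered C5' carbonyl as the vinylogous ester carbonyl needed for the Stork–Danheiser sequence.

Step 10
Reactants: 13 (1R,3aR,8aR)-1-hydroxy-7-methoxy-1,4,4,6-tetramethyl-2,3,3a,4,8,8a-hexahydroazulen-5(1H)-one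
Product: 15 (1R,3aR,8aR)-1-hydroxy-1,4,4,6-tetramethyl-5-(prop-2-en-1-yl)-2,3,3a,4,8,8a-hexahydroazulen-7(1H)-one, via allyl carbinol 14 (not isolated)
Conditions: CH2=CHCH2MgBr (3 equiv), THF, −78 to 0 °C; then 1 M HCl, THF, 0 °C
Reagents that add atoms: allylmagnesium bromide, C=CC[Mg]Br; water, O
Why: In the Stork–Danheiser sequence the allyl Grignard reagent adds 1,2 to the hindered vinylogous ester carbonyl and acid hydrolysis of the enol ether carbinol transposes the enone, which installs the tetrasubstituted C5'=C6' alkene with its three-carbon handle.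

Step 11
Reactants: 15 (1R,3aR,8aR)-1-hydroxy-1,4,4,6-tetramethyl-5-(prop-2-en-1-yl)-2,3,3a,4,8,8a-hexahydroazulen-7(1H)-one
Product: 16 (1R,3aR,7S,8aR)-1,4,4,6-tetramethyl-5-(prop-2-en-1-yl)-1,2,3,3a,4,7,8,8a-octahydroazulene-1,7-diol
Conditions: (R)-2-methyl-CBS-oxazaborolidine (20 mol %), catecholborane, toluene, −78 °C
Reagents that add atoms: none
Why: In the Corey–Bakshi–Shibata reduction the tetrasubstituted alkene carbon acts as the large group, so the (R)-catalyst should deliver hydride to give the 7'S alcohol, which is also the sense of attack on the convex face of the cis-fused bicycle; catecholborane spares the terminal alkene.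

Step 12
Reactants: 16 (1R,3aR,7S,8aR)-1,4,4,6-tetramethyl-5-(prop-2-en-1-yl)-1,2,3,3a,4,7,8,8a-octahydroazulene-1,7-diol
Product: 17 (1R,3aR,7S,8aR)-1,4,4,6-tetramethyl-5-(prop-2-en-1-yl)-1,7-bis(triethylsilyloxy)-1,2,3,3a,4,7,8,8a-octahydroazulene
Conditions: Et3SiOTf (2.5 equiv), 2,6-lutidine, CH2Cl2, −78 to 0 °C
Reagents that add atoms: triethylsilyl trifluoromethanesulfonate, CC[Si](CC)(CC)OS(=O)(=O)C(F)(F)F
Why: Silylation with a silyl triflate should cap both the allylic secondary and the tertiary hydroxyl, which would otherwise be silylated by the hydrosilane or compete as nucleophiles in the cascade.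

Step 13
Reactants: 18 N-methoxy-N-methylacetamide; 19 geranyl bromide
Product: 20 (4E)-N-methoxy-N,5,9-trimethyldeca-4,8-dienamide
Conditions: LiN(i-Pr)2, THF, −78 °C; then 19, −78 to 0 °C
Reagents that add atoms: none
Why: SN2 alkylation of the amide lithium enolate by the reactive allylic bromide should give the chain with the E geometry of the geranyl unit intact.

Step 14
Reactants: 20 (4E)-N-methoxy-N,5,9-trimethyldeca-4,8-dienamide
Product: 21 3-[(2R,3R)-3-{2-[(2R)-3,3-dimethyloxiran-2-yl]ethyl}-3-methyloxiran-2-yl]-N-methoxy-N-methylpropanamide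
Conditions: D-fructose-derived Shi ketone (0.6 equiv), KHSO5 (as 2KHSO5·KHSO4·K2SO4), K2CO3, aqueous Na2B4O7 buffer (pH 10.5), Bu4NHSO4, MeCN/CH2(OMe)2, 0 °C
Reagents that add atoms: potassium peroxymonosulfate, [K+].[O-]S(=O)(=O)OO
Why: In the Shi asymmetric epoxidation the chiral dioxirane should attack both trisubstituted alkenes through the spiro transition state on the same face, which sets C3, C6 and C7 in one operation.

Step 15
Reactants: 21 3-[(2R,3R)-3-{2-[(2R)-3,3-dimethyloxiran-2-yl]ethyl}-3-methyloxiran-2-yl]-N-methoxy-N-methylpropanamide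
Product: 22 5-[(2R,3R)-3-{2-[(2R)-3,3-dimethyloxiran-2-yl]ethyl}-3-methyloxiran-2-yl]pent-1-en-3-one
Conditions: CH2=CHMgBr (1.5 equiv), THF, −78 to 0 °C; inverse quench into cold aqueous NH4Cl
Reagents that add atoms: vinylmagnesium bromide, C=C[Mg]Br
Why: Ketone synthesis from an N-methoxy-N-methylamide stops at the chelated tetrahedral adduct, and trisubstituted epoxides should be inert to the Grignard reagent at low temperature.

Step 16
Reactants: 17 (1R,3aR,7S,8aR)-1,4,4,6-tetramethyl-5-(prop-2-en-1-yl)-1,7-bis(triethylsilyloxy)-1,2,3,3a,4,7,8,8a-octahydroazulene; 22 5-[(2R,3R)-3-{2-[(2R)-3,3-dimethyloxiran-2-yl]ethyl}-3-methyloxiran-2-yl]pent-1-en-3-one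
Product: 23 (2E)-1-[(1R,3aR,7S,8aR)-1,4,4,6-tetramethyl-1,7-bis(triethylsilyloxy)-1,2,3,3a,4,7,8,8a-octahydroazulen-5-yl]-6-[(2R,3R)-3-{2-[(2R)-3,3-dimethyloxiran-2-yl]ethyl}-3-methyloxiran-2-yl]hex-2-en-4-one
Conditions: second-generation Hoveyda–Grubbs catalyst (5 mol %), 22 (2 equiv), CH2Cl2, 40 °C
Reagents that add atoms: none
Why: Cross-metathesis of a terminal alkene with a vinyl ketone should give the E-enone selectively, the tetrasubstituted ring alkene and the epoxides being inert to the ruthenium carbene.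

Step 17
Reactants: 23 (2E)-enone from step 16
Product: 24 triethyl({(3Z)-1-[(1R,3aR,7S,8aR)-1,4,4,6-tetramethyl-1,7-bis(triethylsilyloxy)-1,2,3,3a,4,7,8,8a-octahydroazulen-5-yl]-6-[(2R,3R)-3-{2-[(2R)-3,3-dimethyloxiran-2-yl]ethyl}-3-methyloxiran-2-yl]hex-3-en-4-yl}oxy)silane
Conditions: RhCl(PPh3)3 (2 mol %), Et3SiH (1.5 equiv), toluene, 50 °C
Reagents that add atoms: triethylsilane, CC[SiH](CC)CC
Why: Rhodium-catalysed 1,4-hydrosilylation of the enone through its s-cis conformer should give the (Z)-enol silane regiospecifically on the C11 side, which enolisation of the saturated ketone could not do.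

Step 18
Reactants: 24 (Z)-triethylsilyl enol ether bis-epoxide from step 17
Product: 26 (3R,5aR,6R,9aR)-2,2,5a-trimethyl-6-{2-[(1R,3aR,7S,8aR)-1,4,4,6-tetramethyl-1,7-bis(triethylsilyloxy)-1,2,3,3a,4,7,8,8a-octahydroazulen-5-yl]ethyl}-3-(triethylsilyloxy)octahydro-1-benzoxepin-7(2H)-one, via silyloxy ketone 25 (not isolated)
Conditions: Et3SiOTf (0.3 equiv), 2,6-di-tert-butyl-4-methylpyridine (0.5 equiv), CH2Cl2, −78 °C; Et3N, then aqueous NaHCO3
Reagents that add atoms: none
Why: Et3SiOTf silylates the C6–C7 epoxide and the enol silane carbon C11 opens it at the tertiary carbon C6 with inversion through a chair (6-endo epoxide opening), which closes the cyclohexanone, leaves O7 as a silyl ether in 25 and returns Et3SiOTf; the silyl triflate then activates the C2–C3 epoxide and O7 attacks the tertiary carbon C2 (7-endo-tet), closing the oxepane as the last ring while the silyl group passes to O3, so the whole change is an isomerization catalytic in silyl triflate. The closest known reaction is the Lewis-acid-promoted tandem oxa- and carbacyclization of 1,5-diepoxides terminated by an enol silane, which is known to give this trans-fused oxepane–cyclohexanone ring system from geranyl-derived diepoxides. C6 is set by anti opening of the (6R,7R)-epoxide (E alkene, hence trans ring fusion and axial methyl), C7 and C3 keep the configuration of the Shi epoxides, and C11 is set by the (Z)-enol silane in the chair, which puts the side chain equatorial, the isomer also favoured by equilibration alpha to the ketone. The step needs endo over exo opening at both epoxides and carbon attack before oxygen attack: the first is secured because both attacked carbons are tertiary (methyl on C6, gem-dimethyl on C2) and carry the positive charge of the silyloxiranium ion, the second because the enol silane is a far better nucleophile than an epoxide or ether oxygen, while low temperature and the hindered pyridine suppress proton-driven rearrangement. Should the terminal epoxide be engaged first through the bridged epoxonium ion, the same two bonds would form with the same stereochemical result.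

Step 19
Reactants: 26 tricyclic ketone from step 18
Product: 27 (3R,5aR,6R,7S,9aR)-2,2,5a,7-tetramethyl-6-{2-[(1R,3aR,7S,8aR)-1,4,4,6-tetramethyl-1,7-bis(triethylsilyloxy)-1,2,3,3a,4,7,8,8a-octahydroazulen-5-yl]ethyl}-3-(triethylsilyloxy)decahydro-1-benzoxepin-7-ol
Conditions: MeMgBr, CeCl3, THF, −78 to 0 °C
Reagents that add atoms: methylmagnesium bromide, C[Mg]Br
Why: In this organocerium 1,2-addition to a hindered enolisable ketone the axial face of C10 is blocked by the syn-axial methyl on C6, so the methyl group should enter equatorially and give the axial 10S carbinol.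

Step 20
Reactants: 27 tris(triethylsilyl) ether from step 19
Product: 28 (3R,5aR,6R,7S,9aR)-6-{2-[(1R,3aR,7S,8aR)-1,7-dihydroxy-1,4,4,6-tetramethyl-1,2,3,3a,4,7,8,8a-octahydroazulen-5-yl]ethyl}-2,2,5a,7-tetramethyldecahydro-1-benzoxepine-3,7-diol (CNP0276044.1)
Conditions: Bu4NF, THF, 23 to 45 °C
Reagents that add atoms: none
Why: Fluoride desilylation should remove the three triethylsilyl ethers under non-acidic conditions that do not ionise the allylic or tertiary alcohols.

**Compound list**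

1 | hex-5-en-2-one | CC(=O)CCC=C | starting material
2 | allyl methyl carbonate | C=CCOC(=O)OC | starting material
3 | methyl (2E)-6-oxohept-2-en-1-yl carbonate | CC(=O)CC/C=C/COC(=O)OC | intermediate
4 | 1-methoxy-2-methyl-1-(trimethylsilyloxy)prop-1-ene | COC(O[Si](C)(C)C)=C(C)C | starting material
5 | methyl (3R)-3-ethenyl-2,2-dimethyl-6-oxoheptanoate | COC(=O)C(C)(C)[C@@H](C=C)CCC(C)=O | intermediate
6 | (3R)-3-ethenyl-2,2-dimethylheptane-1,6-diol (both C6 epimers) | OCC(C)(C)[C@@H](C=C)CCC(C)O | intermediate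
7 | (3R)-3-ethenyl-2,2-dimethyl-6-oxoheptanal | O=CC(C)(C)[C@@H](C=C)CCC(C)=O | intermediate
8 | (4E)-hex-4-en-3-one | CCC(=O)/C=C/C | starting material
9 | (2E,8R)-8-ethenyl-6-hydroxy-5,7,7-trimethyldodec-2-ene-4,11-dione (5,6-syn isomers) | C/C=C/C(=O)C(C)C(O)C(C)(C)[C@@H](C=C)CCC(C)=O | intermediate
10 | (4R)-6-hydroxy-5,5,7-trimethyl-4-(3-oxobutyl)cyclohept-2-en-1-one (C6/C7 isomers) | CC1C(O)C(C)(C)[C@H](CCC(C)=O)C=CC1=O | intermediate
11 | (1R,3aR,8aR)-1,5-dihydroxy-1,4,4,6-tetramethyldecahydroazulen-7-one (C5/C6 isomers) | CC1C(O)C(C)(C)[C@@H]2CC[C@@](C)(O)[C@@H]2CC1=O | intermediate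
12 | (1R,3aR,8aR)-1-hydroxy-1,4,4,6-tetramethyloctahydroazulene-5,7-dione | CC1C(=O)C(C)(C)[C@@H]2CC[C@@](C)(O)[C@@H]2CC1=O | intermediate
13 | (1R,3aR,8aR)-1-hydroxy-7-methoxy-1,4,4,6-tetramethyl-2,3,3a,4,8,8a-hexahydroazulen-5(1H)-one | COC1=C(C)C(=O)C(C)(C)[C@@H]2CC[C@@](C)(O)[C@@H]2C1 | intermediate
14 | (1R,3aR,8aR)-7-methoxy-1,4,4,6-tetramethyl-5-(prop-2-en-1-yl)-1,2,3,3a,4,5,8,8a-octahydroazulene-1,5-diol (C5 epimers, formed as magnesium alkoxide) | COC1=C(C)C(O)(CC=C)C(C)(C)[C@@H]2CC[C@@](C)(O)[C@@H]2C1 | intermediate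
15 | (1R,3aR,8aR)-1-hydroxy-1,4,4,6-tetramethyl-5-(prop-2-en-1-yl)-2,3,3a,4,8,8a-hexahydroazulen-7(1H)-one | CC1=C(CC=C)C(C)(C)[C@@H]2CC[C@@](C)(O)[C@@H]2CC1=O | intermediate
16 | (1R,3aR,7S,8aR)-1,4,4,6-tetramethyl-5-(prop-2-en-1-yl)-1,2,3,3a,4,7,8,8a-octahydroazulene-1,7-diol | CC1=C(CC=C)C(C)(C)[C@@H]2CC[C@@](C)(O)[C@@H]2C[C@@H]1O | intermediate
17 | (1R,3aR,7S,8aR)-1,4,4,6-tetramethyl-5-(prop-2-en-1-yl)-1,7-bis(triethylsilyloxy)-1,2,3,3a,4,7,8,8a-octahydroazulene | CC1=C(CC=C)C(C)(C)[C@@H]2CC[C@@](C)(O[Si](CC)(CC)CC)[C@@H]2C[C@@H]1O[Si](CC)(CC)CC | intermediate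
18 | N-methoxy-N-methylacetamide | CON(C)C(C)=O | starting material
19 | geranyl bromide, (2E)-1-bromo-3,7-dimethylocta-2,6-diene | CC(C)=CCC/C(C)=C/CBr | starting material
20 | (4E)-N-methoxy-N,5,9-trimethyldeca-4,8-dienamide | CON(C)C(=O)CC/C=C(\C)CCC=C(C)C | intermediate
21 | 3-[(2R,3R)-3-{2-[(2R)-3,3-dimethyloxiran-2-yl]ethyl}-3-methyloxiran-2-yl]-N-methoxy-N-methylpropanamide | CON(C)C(=O)CC[C@H]1O[C@]1(C)CC[C@H]1OC1(C)C | intermediate
22 | 5-[(2R,3R)-3-{2-[(2R)-3,3-dimethyloxiran-2-yl]ethyl}-3-methyloxiran-2-yl]pent-1-en-3-one | C=CC(=O)CC[C@H]1O[C@]1(C)CC[C@H]1OC1(C)C | intermediate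
23 | (2E)-1-[(1R,3aR,7S,8aR)-1,4,4,6-tetramethyl-1,7-bis(triethylsilyloxy)-1,2,3,3a,4,7,8,8a-octahydroazulen-5-yl]-6-[(2R,3R)-3-{2-[(2R)-3,3-dimethyloxiran-2-yl]ethyl}-3-methyloxiran-2-yl]hex-2-en-4-one | CC1=C(C/C=C/C(=O)CC[C@H]2O[C@]2(C)CC[C@H]2OC2(C)C)C(C)(C)[C@@H]2CC[C@@](C)(O[Si](CC)(CC)CC)[C@@H]2C[C@@H]1O[Si](CC)(CC)CC | intermediate
24 | triethyl({(3Z)-1-[(1R,3aR,7S,8aR)-1,4,4,6-tetramethyl-1,7-bis(triethylsilyloxy)-1,2,3,3a,4,7,8,8a-octahydroazulen-5-yl]-6-[(2R,3R)-3-{2-[(2R)-3,3-dimethyloxiran-2-yl]ethyl}-3-methyloxiran-2-yl]hex-3-en-4-yl}oxy)silane | CC1=C(CC/C=C(\O[Si](CC)(CC)CC)CC[C@H]2O[C@]2(C)CC[C@H]2OC2(C)C)C(C)(C)[C@@H]2CC[C@@](C)(O[Si](CC)(CC)CC)[C@@H]2C[C@@H]1O[Si](CC)(CC)CC | intermediate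
25 | (2R,3R,4R)-3-{2-[(2R)-3,3-dimethyloxiran-2-yl]ethyl}-3-methyl-2-{2-[(1R,3aR,7S,8aR)-1,4,4,6-tetramethyl-1,7-bis(triethylsilyloxy)-1,2,3,3a,4,7,8,8a-octahydroazulen-5-yl]ethyl}-4-(triethylsilyloxy)cyclohexan-1-one | CC1=C(CC[C@@H]2[C@@](C)(CC[C@H]3OC3(C)C)[C@H](O[Si](CC)(CC)CC)CCC2=O)C(C)(C)[C@@H]2CC[C@@](C)(O[Si](CC)(CC)CC)[C@@H]2C[C@@H]1O[Si](CC)(CC)CC | intermediate
26 | (3R,5aR,6R,9aR)-2,2,5a-trimethyl-6-{2-[(1R,3aR,7S,8aR)-1,4,4,6-tetramethyl-1,7-bis(triethylsilyloxy)-1,2,3,3a,4,7,8,8a-octahydroazulen-5-yl]ethyl}-3-(triethylsilyloxy)octahydro-1-benzoxepin-7(2H)-one | CC1=C(CC[C@@H]2[C@@]3(C)CC[C@@H](O[Si](CC)(CC)CC)C(C)(C)O[C@@H]3CCC2=O)C(C)(C)[C@@H]2CC[C@@](C)(O[Si](CC)(CC)CC)[C@@H]2C[C@@H]1O[Si](CC)(CC)CC | intermediate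
27 | (3R,5aR,6R,7S,9aR)-2,2,5a,7-tetramethyl-6-{2-[(1R,3aR,7S,8aR)-1,4,4,6-tetramethyl-1,7-bis(triethylsilyloxy)-1,2,3,3a,4,7,8,8a-octahydroazulen-5-yl]ethyl}-3-(triethylsilyloxy)decahydro-1-benzoxepin-7-ol | CC1=C(CC[C@@H]2[C@@]3(C)CC[C@@H](O[Si](CC)(CC)CC)C(C)(C)O[C@@H]3CC[C@]2(C)O)C(C)(C)[C@@H]2CC[C@@](C)(O[Si](CC)(CC)CC)[C@@H]2C[C@@H]1O[Si](CC)(CC)CC | intermediate
28 | (3R,5aR,6R,7S,9aR)-6-{2-[(1R,3aR,7S,8aR)-1,7-dihydroxy-1,4,4,6-tetramethyl-1,2,3,3a,4,7,8,8a-octahydroazulen-5-yl]ethyl}-2,2,5a,7-tetramethyldecahydro-1-benzoxepine-3,7-diol (CNP0276044.1) | CC1=C(CC[C@@H]2[C@@]3(C)CC[C@@H](O)C(C)(C)O[C@@H]3CC[C@]2(C)O)C(C)(C)[C@@H]2CC[C@@](C)(O)[C@@H]2C[C@@H]1O | target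

**Step count and risks**

Total step count: 20. Longest linear sequence: 17 (steps 1–12, then 16–20); steps 13–15 run in parallel.

Steps most likely to fail:

1. Step 18. The silylated epoxides may be diverted into hydride or alkyl shifts, the wrong epoxide oxygen may attack (5-exo, tetrahydrofuran formation), the oxygen closure may go 6-exo, or the activated ketone or the allylic silyl ether of the hydroazulene may be captured by the tetrasubstituted alkene. Fallback: the bicyclization is taken out of the full skeleton and the halves are joined afterwards; it sets out from 22 and 13 and comes back at 28. Cross-metathesis of 22 with allyl benzyl ether should give the benzyloxy enone F1, and RhCl(PPh3)3/Et3SiH the (Z)-enol silane F2. The same Et3SiOTf cascade, now on a chain without any other alkene or silyl ether, should give the bicyclic ketone F3. MeMgBr/CeCl3 should then give the tertiary alcohol F4, H2 over Pd/C the primary alcohol F5, and I2/PPh3/imidazole the iodide F6. Separately, 13 is silylated (Et3SiOTf, 2,6-lutidine) to the vinylogous ester silyl ether F7. F6 is converted with t-BuLi (3 equiv) and CeCl3 into its organocerium reagent, which adds to the C5' carbonyl of F7; aqueous HCl then effects the Stork–Danheiser transposition and removes the silyl groups to give the enone triol F8. Corey–Bakshi–Shibata reduction of F8 as in step 11 should give 28.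

2. Step 7. The enone may be reduced without C–C bond formation, or the facial control at C1' may be poor. Fallback: the ring is closed by carbopalladation and the hydroxyl is added afterwards; it sets out from 10 and comes back at 11. Silylation of 10 (Et3SiOTf, 2,6-lutidine) should give the silyl ether F9, and KN(SiMe3)2/PhNTf2 at −78 °C the kinetic enol triflate F10 of the methyl ketone. A reductive Heck cyclization (Pd(OAc)2, PPh3, HCO2Na, DMF) adds the alkenyl group 5-exo to the enone from the tether face and should give the cis-fused methylidene ketone F11. Mukaiyama hydration (Mn(dpm)3, PhSiH3, O2, then P(OEt)3) should place the hydroxyl on the convex face to give the tertiary alcohol F12, and Bu4NF then gives 11.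

3. Step 2. The branched-to-linear ratio or the enantioselectivity may be low with the hindered silyl ketene acetal, or the free ketone may be attacked. Fallback: the centre is made by chirality transfer in a sigmatropic rearrangement; it sets out from 1 and comes back at 5. Cross-metathesis of 1 with (S)-but-3-en-2-ol should give (5E,7S)-7-hydroxyoct-5-en-2-one F13. Johnson–Claisen rearrangement with trimethyl orthoisobutyrate (propionic acid cat., 140 °C) passes the carbinol configuration through a chair to the new C–C bond and should give methyl (3R,4E)-2,2-dimethyl-3-(3-oxobutyl)hex-4-enoate F14. Ethenolysis (ethene, second-generation Hoveyda–Grubbs catalyst) trims the propenyl group to the vinyl group of 5.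

**Further compounds**

F1 | step 18 | (2E)-1-(benzyloxy)-6-[(2R,3R)-3-{2-[(2R)-3,3-dimethyloxiran-2-yl]ethyl}-3-methyloxiran-2-yl]hex-2-en-4-one | O=C(/C=C/COCc1ccccc1)CC[C@H]1O[C@]1(C)CC[C@H]1OC1(C)C
F2 | step 18 | {[(3Z)-1-(benzyloxy)-6-[(2R,3R)-3-{2-[(2R)-3,3-dimethyloxiran-2-yl]ethyl}-3-methyloxiran-2-yl]hex-3-en-4-yl]oxy}triethylsilane | CC[Si](CC)(CC)O/C(=C\CCOCc1ccccc1)CC[C@H]1O[C@]1(C)CC[C@H]1OC1(C)C
F3 | step 18 | (3R,5aR,6R,9aR)-6-[2-(benzyloxy)ethyl]-2,2,5a-trimethyl-3-(triethylsilyloxy)octahydro-1-benzoxepin-7(2H)-one | c1ccccc1COCC[C@@H]2[C@@]3(C)CC[C@@H](O[Si](CC)(CC)CC)C(C)(C)O[C@@H]3CCC2=O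
F4 | step 18 | (3R,5aR,6R,7S,9aR)-6-[2-(benzyloxy)ethyl]-2,2,5a,7-tetramethyl-3-(triethylsilyloxy)decahydro-1-benzoxepin-7-ol | c1ccccc1COCC[C@@H]2[C@@]3(C)CC[C@@H](O[Si](CC)(CC)CC)C(C)(C)O[C@@H]3CC[C@]2(C)O
F5 | step 18 | (3R,5aR,6R,7S,9aR)-6-(2-hydroxyethyl)-2,2,5a,7-tetramethyl-3-(triethylsilyloxy)decahydro-1-benzoxepin-7-ol | OCC[C@@H]1[C@@]2(C)CC[C@@H](O[Si](CC)(CC)CC)C(C)(C)O[C@@H]2CC[C@]1(C)O
F6 | step 18 | (3R,5aR,6R,7S,9aR)-6-(2-iodoethyl)-2,2,5a,7-tetramethyl-3-(triethylsilyloxy)decahydro-1-benzoxepin-7-ol | ICC[C@@H]1[C@@]2(C)CC[C@@H](O[Si](CC)(CC)CC)C(C)(C)O[C@@H]2CC[C@]1(C)O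
F7 | step 18 | (1R,3aR,8aR)-7-methoxy-1,4,4,6-tetramethyl-1-(triethylsilyloxy)-2,3,3a,4,8,8a-hexahydroazulen-5(1H)-one | COC1=C(C)C(=O)C(C)(C)[C@@H]2CC[C@@](C)(O[Si](CC)(CC)CC)[C@@H]2C1
F8 | step 18 | (1R,3aR,8aR)-5-{2-[(3R,5aR,6R,7S,9aR)-3,7-dihydroxy-2,2,5a,7-tetramethyldecahydro-1-benzoxepin-6-yl]ethyl}-1-hydroxy-1,4,4,6-tetramethyl-2,3,3a,4,8,8a-hexahydroazulen-7(1H)-one | CC1=C(CC[C@@H]2[C@@]3(C)CC[C@@H](O)C(C)(C)O[C@@H]3CC[C@]2(C)O)C(C)(C)[C@@H]2CC[C@@](C)(O)[C@@H]2CC1=O
F9 | step 7 | (4R)-5,5,7-trimethyl-4-(3-oxobutyl)-6-(triethylsilyloxy)cyclohept-2-en-1-one | CC1C(O[Si](CC)(CC)CC)C(C)(C)[C@H](CCC(C)=O)C=CC1=O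
F10 | step 7 | 4-[(1R)-2,2,4-trimethyl-5-oxo-3-(triethylsilyloxy)cyclohept-6-en-1-yl]but-1-en-2-yl trifluoromethanesulfonate | CC1C(O[Si](CC)(CC)CC)C(C)(C)[C@H](CCC(=C)OS(=O)(=O)C(F)(F)F)C=CC1=O
F11 | step 7 | (3aR,8aR)-4,4,6-trimethyl-1-methylidene-5-(triethylsilyloxy)decahydroazulen-7-one | CC1C(O[Si](CC)(CC)CC)C(C)(C)[C@@H]2CCC(=C)[C@@H]2CC1=O
F12 | step 7 | (1R,3aR,8aR)-1-hydroxy-1,4,4,6-tetramethyl-5-(triethylsilyloxy)decahydroazulen-7-one | CC1C(O[Si](CC)(CC)CC)C(C)(C)[C@@H]2CC[C@@](C)(O)[C@@H]2CC1=O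
F13 | step 2 | (5E,7S)-7-hydroxyoct-5-en-2-one | C[C@H](O)/C=C/CCC(C)=O
F14 | step 2 | methyl (3R,4E)-2,2-dimethyl-3-(3-oxobutyl)hex-4-enoate | COC(=O)C(C)(C)[C@@H](/C=C/C)CCC(C)=O
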